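**Plan**

1. Numbering: C7 is the carbinol carbon, C8 the methyl-bearing carbon; ring A is the phenol ring (C1' carries C8, C2' OH, C3' OMe, C5' allyl); ring B is the veratryl ring.
2. Feature used: C8, OH and OMe sit on the three adjacent ring A carbons C1', C2' and C3', so C1' and C2' can be the two carbons of 3-methoxybenzyne, which takes up C8 and an acetyl group (a masked OH) in one operation.
3. Retrosynthetic cuts, in order: C5'–allyl (para-Claisen from the C2' allyl ether), C7–H (ketone), C7–ring B (Weinreb amide plus aryl Grignard reagent), C2'–O (Baeyer–Villiger of a C2' acetyl group), then C1'–C8 together with C2'–C(acetyl) (aryne insertion into the C2–C3 bond of methyl 2-methyl-3-oxobutanoate).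
4. Forward: ring A is joined to C8 and to the acetyl carbon first, the ester carbon (future C7) is then linked to ring B, the ketone is reduced, and the allyl group moves from O to C5' last; no ring is formed.
5. Stereochemistry: C8 stays racemic and base-labile up to the ketone; one asymmetric hydrogenation under dynamic kinetic resolution sets C7 (S, catalyst control) and C8 (S, Felkin–Anh matching).

Key step: step 1

Remark: the sense of hydride delivery in step 6 is taken from simple aryl alkyl ketones, which the (R)-xylbinap/(R)-daipen ruthenium dichloride complex reduces to S carbinols; in the ketone of step 6 O, ring B and C8 rank in the same order, so the same catalyst is assumed to give 7S.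

**Route**

Step 1
Reactants: 1 3-methoxy-2-(trimethylsilyl)phenyl trifluoromethanesulfonate; 2 methyl 2-methyl-3-oxobutanoate
Product: 5 methyl 2-(2-acetyl-3-methoxyphenyl)propanoate (racemic), via 3-methoxybenzyne 3 (not isolated), via benzocyclobutene alkoxide 4 (not isolated)
Conditions: CsF (2.5 equiv), MeCN, 80 °C
Reagents that add atoms: none
Why: Fluoride removes the silyl group of 1 and triflate leaves to give aryne 3; the cesium enolate of 2 adds through its α-carbon (the future C8) to the aryne carbon meta to OMe (C1'), and the aryl anion thus placed at C2', next to OMe, adds to the ketone carbonyl in a 4-exo-trig closure to give alkoxide 4. Strain-driven retro-aldol-type opening of 4 breaks the former C2–C3 bond of the keto ester, leaving the acetyl group on C2' and an ester enolate at C8 that is protonated by the medium. The closest known reaction type is the acyl-alkylation of arynes with β-keto esters (formal insertion into the C–C σ bond), which is established for 3-methoxybenzyne and for α-substituted keto esters. The only ring closed is the transient four-membered one, which does not survive into 5. C8 is formed without control and is racemic; it stays epimerisable and is fixed only in step 6. The step needs regioselectivity, secured by the inductively withdrawing OMe that directs the nucleophile to the remote aryne carbon and the developing charge to the carbon next to oxygen, and chemoselectivity of the ring closure for the ketone over the ester carbonyl, secured by the higher electrophilicity of the ketone.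

Step 2
Reactants: 5 methyl 2-(2-acetyl-3-methoxyphenyl)propanoate (racemic)
Product: 6 methyl 2-[2-(acetyloxy)-3-methoxyphenyl]propanoate (racemic)
Conditions: mCPBA, TFA (cat.), CH2Cl2, 0 °C to rt
Reagents that add atoms: mCPBA, 3-chloroperoxybenzoic acid, O=C(OO)c1cccc(Cl)c1
Why: Baeyer–Villiger oxidation, in which the electron-rich ortho-methoxy aryl group migrates in preference to methyl in the Criegee adduct, so the acetyl group becomes the C2' aryl acetate while the methyl ester and the benzylic C8–H are left alone.

Step 3
Reactants: 6 methyl 2-[2-(acetyloxy)-3-methoxyphenyl]propanoate (racemic)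
Product: 8 methyl 2-[3-methoxy-2-(prop-2-en-1-yloxy)phenyl]propanoate (racemic), via potassium phenoxide 7 (not isolated)
Conditions: K2CO3, MeOH, rt; then allyl bromide, 40 °C
Reagents that add atoms: allyl bromide, C=CCBr
Why: Methanolysis of the aryl acetate releases phenoxide 7, which is trapped in the same flask by Williamson O-allylation; methanol as solvent keeps any benzofuranone formed by attack of the phenoxide on the neighbouring ester ring-opened, so C-allylation at C8 should not compete.

Step 4
Reactants: 8 methyl 2-[3-methoxy-2-(prop-2-en-1-yloxy)phenyl]propanoate (racemic)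
Product: 9 N-methoxy-2-[3-methoxy-2-(prop-2-en-1-yloxy)phenyl]-N-methylpropanamide (racemic)
Conditions: MeNH(OMe)·HCl, iPrMgCl, THF, −20 to 0 °C
Reagents that add atoms: N,O-dimethylhydroxylamine hydrochloride, CNOC.Cl
Why: Weinreb amide formation by aminolysis of the methyl ester with the chloromagnesium amide generated in the flask, a standard conversion that the aryl allyl ether tolerates.

Step 5
Reactants: 9 N-methoxy-2-[3-methoxy-2-(prop-2-en-1-yloxy)phenyl]-N-methylpropanamide (racemic); 10 4-bromo-1,2-dimethoxybenzene
Product: 12 1-(3,4-dimethoxyphenyl)-2-[3-methoxy-2-(prop-2-en-1-yloxy)phenyl]propan-1-one (racemic), via aryl Grignard reagent 11 (not isolated)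
Conditions: 10, Mg turnings, THF, 40 °C; then 9, THF, 0 °C to rt; aq NH4Cl
Reagents that add atoms: none
Why: Grignard acylation of a Weinreb amide, in which the five-membered magnesium chelate holds the tetrahedral adduct until work-up, so the C7–ring B bond is formed once and the ketone is released without over-addition.

Step 6
Reactants: 12 1-(3,4-dimethoxyphenyl)-2-[3-methoxy-2-(prop-2-en-1-yloxy)phenyl]propan-1-one (racemic)
Product: 13 (1S,2S)-1-(3,4-dimethoxyphenyl)-2-[3-methoxy-2-(prop-2-en-1-yloxy)phenyl]propan-1-ol
Conditions: trans-RuCl2[(R)-xylbinap][(R)-daipen] (1 mol %), t-BuOK (20 mol %), H2 (10 atm), i-PrOH, 25 °C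
Reagents that add atoms: none
Why: Noyori-type asymmetric hydrogenation of an aryl ketone under dynamic kinetic resolution, a reaction type established for base-labile α-aryl ketones: t-BuOK interconverts the enantiomers of 12 through the enolate faster than either is reduced, the (R,R)-configured catalyst delivers hydride to the Re face of C7 (giving 7S), and only the 8S enantiomer can accept it in a Felkin–Anh arrangement with ring A anti to the incoming hydride, so the anti (7S,8S) alcohol should result while the allyl ether is not touched by this carbonyl-selective catalyst.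

Step 7
Reactants: 13 (1S,2S)-1-(3,4-dimethoxyphenyl)-2-[3-methoxy-2-(prop-2-en-1-yloxy)phenyl]propan-1-ol
Product: 14 (1S,2S)-1-(3,4-dimethoxyphenyl)-2-[2-hydroxy-3-methoxy-5-(prop-2-en-1-yl)phenyl]propan-1-ol
Conditions: PhNEt2, 190 °C, sealed tube, argon
Reagents that add atoms: none
Why: Aromatic para-Claisen rearrangement: with both ortho positions (C1' and C3') substituted, the first [3,3] shift to an ortho-dienone is followed by a Cope [3,3] shift to C5' and tautomerisation, which places the allyl group para to the new phenol; no bond at C7 or C8 takes part, so both stereocentres should be retained in the buffered, non-acidic amine solvent.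

**Compound list**

1 | 3-methoxy-2-(trimethylsilyl)phenyl trifluoromethanesulfonate | COc1cccc(OS(=O)(=O)C(F)(F)F)c1[Si](C)(C)C | starting material
2 | methyl 2-methyl-3-oxobutanoate (racemic) | COC(=O)C(C)C(C)=O | starting material
3 | 3-methoxybenzyne | COC1=CC=CC#C1 | intermediate (not isolated)
4 | cesium 2-methoxy-7-(methoxycarbonyl)-7,8-dimethylbicyclo[4.2.0]octa-1,3,5-trien-8-olate (benzocyclobutene alkoxide) | COC(=O)C1(C)c2cccc(OC)c2C1(C)[O-].[Cs+] | intermediate (not isolated)
5 | methyl 2-(2-acetyl-3-methoxyphenyl)propanoate (racemic) | COC(=O)C(C)c1cccc(OC)c1C(C)=O | intermediate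
6 | methyl 2-[2-(acetyloxy)-3-methoxyphenyl]propanoate (racemic) | COC(=O)C(C)c1cccc(OC)c1OC(C)=O | intermediate
7 | potassium 2-methoxy-6-(1-methoxy-1-oxopropan-2-yl)phenolate (racemic) | COC(=O)C(C)c1cccc(OC)c1[O-].[K+] | intermediate (not isolated)
8 | methyl 2-[3-methoxy-2-(prop-2-en-1-yloxy)phenyl]propanoate (racemic) | COC(=O)C(C)c1cccc(OC)c1OCC=C | intermediate
9 | N-methoxy-2-[3-methoxy-2-(prop-2-en-1-yloxy)phenyl]-N-methylpropanamide (racemic) | CON(C)C(=O)C(C)c1cccc(OC)c1OCC=C | intermediate
10 | 4-bromo-1,2-dimethoxybenzene (4-bromoveratrole) | COc1ccc(Br)cc1OC | starting material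
11 | (3,4-dimethoxyphenyl)magnesium bromide | COc1ccc([Mg]Br)cc1OC | intermediate (not isolated)
12 | 1-(3,4-dimethoxyphenyl)-2-[3-methoxy-2-(prop-2-en-1-yloxy)phenyl]propan-1-one (racemic) | COc1ccc(cc1OC)C(=O)C(C)c1cccc(OC)c1OCC=C | intermediate
13 | (1S,2S)-1-(3,4-dimethoxyphenyl)-2-[3-methoxy-2-(prop-2-en-1-yloxy)phenyl]propan-1-ol | C=CCOc1c(OC)cccc1[C@H](C)[C@H](O)c1ccc(OC)c(OC)c1 | intermediate
14 | (1S,2S)-1-(3,4-dimethoxyphenyl)-2-[2-hydroxy-3-methoxy-5-(prop-2-en-1-yl)phenyl]propan-1-ol | C=CCc1cc(OC)c(O)c([C@H](C)[C@H](O)c2ccc(OC)c(OC)c2)c1 | target

**Summary**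

Total steps: 7. Longest linear sequence: 7 steps (1 to 14); the aryl Grignard reagent is made in the flask of step 5.

Steps most likely to fail:

Step 6. The enantiomers of the ketone may interconvert too slowly relative to hydrogenation, or catalyst control at C7 and Felkin–Anh preference at C8 may reinforce each other only weakly, so that diastereo- and enantioselectivity erode. Fallback, setting out from 12: substrate-controlled Felkin–Anh reduction with LiBH(s-Bu)3 in THF at −78 °C should give the racemic anti-1-(3,4-dimethoxyphenyl)-2-[3-methoxy-2-(prop-2-en-1-yloxy)phenyl]propan-1-ol F1. Its enantiomers are then separated by preparative chromatography on a chiral stationary phase (amylose or cellulose carbamate), and the (1S,2S) enantiomer is 13, where the route is rejoined.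

Step 7. At the temperature needed for the two sigmatropic shifts, the newly formed phenol may protonate the electron-rich benzylic carbinol; ionisation at C7 would then scramble its configuration or close a dihydrobenzofuran onto the phenol oxygen. Fallback, setting out from 13: the carbinol is silylated (TBSOTf, 2,6-lutidine, CH2Cl2, −78 °C) to the tert-butyldimethylsilyl ether of 13 F2. The para-Claisen rearrangement is run on this ether (PhNEt2, 190 °C) to give the tert-butyldimethylsilyl ether of 14 F3, and the silyl group is removed with Bu4NF in THF to arrive at 14. A silyl shift from the C7 oxygen to the phenol oxygen during heating would be harmless, since both isomers give 14 on desilylation.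

Step 1. With the α-branched keto ester, the aryl anion formed after the first C–C bond may be protonated before it closes onto the ketone, diverting material to plain α-arylation, and the congested benzylic centre may slow the insertion. Fallback, setting out from 1: the aryne is generated in the same way but intercepted with commercial methyl 3-oxobutanoate (COC(=O)CC(C)=O), the unbranched partner, to give methyl 2-(2-acetyl-3-methoxyphenyl)acetate F4 by the same insertion. Baeyer–Villiger oxidation (mCPBA, TFA) should give methyl 2-[2-(acetyloxy)-3-methoxyphenyl]acetate F5, and methanolysis with O-allylation (K2CO3, MeOH, allyl bromide) methyl 2-[3-methoxy-2-(prop-2-en-1-yloxy)phenyl]acetate F6. Enolate methylation (LiN(i-Pr)2, THF, −78 °C; MeI) then installs the C8 methyl group and returns to the route at 8.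

**Further compounds**

F1 | step 6 | racemic anti-1-(3,4-dimethoxyphenyl)-2-[3-methoxy-2-(prop-2-en-1-yloxy)phenyl]propan-1-ol, (1S,2S) and (1R,2R) enantiomers | C=CCOc1c(OC)cccc1[C@H](C)[C@H](O)c1ccc(OC)c(OC)c1.C=CCOc1c(OC)cccc1[C@@H](C)[C@@H](O)c1ccc(OC)c(OC)c1
F2 | step 7 | tert-butyl{(1S,2S)-1-(3,4-dimethoxyphenyl)-2-[3-methoxy-2-(prop-2-en-1-yloxy)phenyl]propoxy}dimethylsilane | C=CCOc1c(OC)cccc1[C@H](C)[C@H](O[Si](C)(C)C(C)(C)C)c1ccc(OC)c(OC)c1
F3 | step 7 | 2-[(1S,2S)-1-{[tert-butyl(dimethyl)silyl]oxy}-1-(3,4-dimethoxyphenyl)propan-2-yl]-6-methoxy-4-(prop-2-en-1-yl)phenol | C=CCc1cc(OC)c(O)c([C@H](C)[C@H](O[Si](C)(C)C(C)(C)C)c2ccc(OC)c(OC)c2)c1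
F4 | step 1 | methyl 2-(2-acetyl-3-methoxyphenyl)acetate | COC(=O)Cc1cccc(OC)c1C(C)=O
F5 | step 1 | methyl 2-[2-(acetyloxy)-3-methoxyphenyl]acetate | COC(=O)Cc1cccc(OC)c1OC(C)=O
F6 | step 1 | methyl 2-[3-methoxy-2-(prop-2-en-1-yloxy)phenyl]acetate | COC(=O)Cc1cccc(OC)c1OCC=C
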